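The readings stem from a simulated flask with made-up constants; the scatter is artificial.

Leave this flask's charge of Q as weighed, add no J, and come back at 25 h.

- north: D 12 mM; Q 4.8 mM; J 2.4 mM; run made earlier
- flask: D 12 mM; Q 9.60 mM; J 2.40 mM; time 25 h

north run (percent of the D charged): time / h: Z / % = 0.667: 6.3; 2.00: 11.7; 4.00: 12.6; 5.00: 12.3; 8.00: 11.6

(each reading ± 0.3 percentage points)

- the reaction counts as stopped when no species that holds the D changes by six tenths of a point or more over the second half of the time

- the state of affairs at 25 h: stopped, and by what, or still going (all of D has reacted / Q has run out first / forward and back rates have come level / it is still moving)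
- how much Z there is at 25 h, in percent of the D charged
- amount of Z if the flask were left three thousand times as long, in percent of the D charged

I read the north run, with its highest reading of 12.6% at 4.00 h and its sag to 11.6% at 8.00 h, as D + Q ⇌ Z with J taking up Q one to one. The peak is then a kinetic overshoot, and the tail moves towards thermodynamic control. If J has taken its whole charge by the last reading, free Q is 21.0% of its charge, and the hold, Z over D per mM of free Q, is 0.130 /mM. Z is still falling there, so I take this as the high side.

In this flask the same hold, with J's charge taken off Q, gives Z near 31.1%. Free Q in this flask is then 36.1% of a larger charge, so J should react sooner than in north, and I expect the flask level by 25 h, with that Z as my high side both then and much later. The forecast puts Z at 20.1% and 19.5% much later, and its verdict is it is still moving, on the reckoning that “Z falls about 1 point between 12.5 and 25 h”.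

The flask at 25 h stands thus: forward and back rates have come level; Z is at 26.5%, and at 26.5% much later.

    D + Q ⇌ Z (K = 89.0 /M, k = 0.00780 /M/s)
    J + Q ⇌ E (K = 14000 /M, k = 0.0390 /M/s)

At 25.0 h the J step, taken by itself, relaxes with a half-life of 1.18 h, and half of the turnover to Z is done by 0.728 h, both far shorter than the 25 h allowed. The hold in this flask stands at 0.0890 /mM, and in the neighbour charged with 38 mM of Q, where Z reaches 70.7%, it stands at 0.0890 /mM.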